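The leftover was what I looked at first: each Z came with 1.10 equiv of E, so a flask that spends one E per Z keeps a spare of 0.100 equiv. You wanted a quick number for the three new flasks, and this spare was where I started.

| flask | Z | E | X | temperature | remark | time |
|---|---|---|---|---|---|---|
| south-west | 0.050 M | 1.1 equiv | 0.050 equiv (fed, over 15 min) | 35 °C | run made earlier; the fed solution adds 1.0 times the starting volume |  |
| west | 0.075 M | 1.1 equiv | 0.050 equiv (fed, over 15 min) | 60 °C | run made earlier; the fed solution adds 1.0 times the starting volume |  |
| north | 0.10 M | 1.1 equiv | 0.075 equiv (fed, over 15 min) | 35 °C | run made earlier; the fed solution adds 1.0 times the starting volume |  |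
| dusk | 0.10 M | 1.10 equiv | 0.0500 equiv (fed, over 15 min) | 40 °C | the fed solution adds 1.0 times the starting volume | 50 min |
| summer | 0.10 M | 1.10 equiv | 0.0500 equiv (fed, over 15 min) | 60 °C | the fed solution adds 1.0 times the starting volume | 50 min |
| spring | 0.10 M | 1.10 equiv | 0.0500 equiv (fed, over 15 min) | 80 °C | the fed solution adds 1.0 times the starting volume | 50 min |

- south-west (time / min: D / %, Z / %, Q / %): 15.0: 0.3, 98.2, 1.8; 30.0: 0.1, 99.7, 2.7; 50.0: 0.4, 95.5, 3.5; 60.0: 1.4, 94.9, 5.0
- west (time / min: D / %, Z / %, Q / %): 2.00: 0, 96.3, 2.1; 4.00: 1.4, 94.1, 4.2; 10.0: 1.9, 89.7, 7.4; 20.0: 9.2, 82.7, 11.0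
- north (time / min: D / %, Z / %, Q / %): 5.00: 0.4, 99.1, 1.6; 12.0: 0.9, 97.0, 1.7; 25.0: 1.5, 94.7, 3.2; 60.0: 1.8, 91.3, 5.1

(each reading ± 1 percentage point)

1. which of these there is most of at the end, counted by the Z in it, dusk (D / Q / Z)
2. which of these there is most of at the end, counted by the Z in it, summer (D / Q / Z)
3. which of these there is most of at the end, counted by the Z in it, spring (D / Q / Z)
4. the largest of these amounts at the end, in percent of the Z charged, dusk
5. the largest of these amounts at the end, in percent of the Z charged, summer
6. the largest of these amounts at the end, in percent of the Z charged, spring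

- charges are per starting volume, the dose included; the dosed solution carries all of it

Your hunch was the forecast: Z largest in dusk at 91%, Z largest in summer at 63%, and D largest in spring at 60%, with “a consecutive path, Z → Q → D, with Q levelling off”. I took that path and added a supposition of my own: the step from Q to D takes a second E. The readings hold no E, so it stayed a supposition.

It turns E into a budget. Counted in percent of the Z charged, a flask pays once for each point of Q and twice for each point of D, out of a charge of 110%. I called the D ceiling the amount of D that the E charge can pay for once Q is paid, which is E charged minus Q, divided by two. Spring had no reading of its own, so I took the west reading of Q as a stand-in, 11.0% at 20.0 min with a scatter of 1 percentage point, although that run differs from spring in both temperature and Z, and I got 49.5%.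

For spring I committed to D levelling near that ceiling, with E as the limiting reagent. There I parted from the forecast, whose 60% stood 10 points higher. For dusk and summer I kept the forecast.

Spring ended with D at 45.8%, dusk with Z at 88.2%, and summer with Z at 53.4%.

    Z + E + L → Q + 2 L (k = 0.0901 L² mol⁻² s⁻¹, Ea = 44.0 kJ mol⁻¹)
    Z + E → Q + L (k = 6.40 × 10⁻⁴ L mol⁻¹ s⁻¹, Ea = 65.0 kJ mol⁻¹)
    X + L ⇌ G, settled at all times (K = 83000 L mol⁻¹, ΔH = −3.00 kJ mol⁻¹)
    E + Q → D (k = 0.00449 L mol⁻¹ s⁻¹, Ea = 65.0 kJ mol⁻¹)
    (constants at 40 °C)

Spring had 1.5% of its E left at 50.0 min. Its Q stood at 16.8%, which moved my ceiling from 49.5% to 46.6%, against D at 45.8%. The neighbour of dusk with 4.40 equiv of E ended with Q at 24.9% and D at 49.4%, so the same budget left 71.9% of its E charge unpaid, and at 50.0 min that flask still held 71.9% of its E charge.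

Readings and results come from a simulation for an exercise; noise was put on by code.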